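**Plan**

- In the target, (5S)-5-hydroxy-5-nonadecylcyclohex-2-en-1-one, the C5 hydroxyl oxygen sits 1,3 to the C1 carbonyl oxygen and both ring arms (C4 and C6) start at C5. C5 is therefore treated as the carbinol carbon of a tertiary divinyl carbinol whose own oxygen can carry silicon to the end of one vinyl group.
- Retrosynthetic cuts, in order: move C2=C3 back to C3=C4 and cut that alkene (ring-closing metathesis); cut C1–C2 (allyl addition to an aldehyde); trade C1–O for C1–Si (Tamao oxidation); cut Si–C1 (tethered hydrosilylation); cut both C5–vinyl bonds (ester plus vinyl Grignard).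
- Forward: methyl icosanoate → divinyl carbinol → hydrosilyl ether → 1,2-oxasilolane (temporary ring, key step) → 1,3-diol → β-hydroxy aldehyde → allyl adduct → cyclohexene (the carbocycle, by metathesis) → β,γ-enone → conjugated enone.
- Stereochemistry: C5 is the only stereocentre. It is created when the chiral rhodium catalyst picks one of two enantiotopic vinyl groups. No bond at C5 is touched afterwards; the descriptor changes from R to S at the end only because the CIP ranking of the two ring arms changes.

Key step: step 3

Assumption: which enantiomer of DIOP gives the (5R)-oxasilolane cannot be derived from the precedent on secondary bis(2-propenyl)carbinols. The route is written with the enantiomer that delivers the drawn configuration, to be identified from the first run.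

**Step 1**
Reactants: 1 methyl icosanoate; 2 vinylmagnesium bromide
Product: 4 3-nonadecylpenta-1,4-dien-3-ol, via docos-1-en-3-one 3 (not isolated)
Conditions: CeCl3 (anhydrous, 2.5 equiv), 2 (3 equiv), THF, −78 → 0 °C; then aq NH4Cl
Reagents that add atoms: vinylmagnesium bromide, C=C[Mg]Br
Why: Double Grignard addition to an ester, in which the first vinyl addition and loss of methoxide give enone 3 and the cerium-modified reagent then attacks its carbonyl 1,2 rather than in the conjugate sense; no stereocentre forms because the two vinyl groups are identical.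

**Step 2**
Reactants: 4 3-nonadecylpenta-1,4-dien-3-ol; 5 chlorodiphenylsilane
Product: 6 [(3-nonadecylpenta-1,4-dien-3-yl)oxy]diphenylsilane
Conditions: Ph2SiHCl (1.3 equiv), Et3N (2 equiv), DMAP (0.1 equiv), CH2Cl2, 0 °C → rt
Reagents that add atoms: chlorodiphenylsilane, Cl[SiH](c1ccccc1)c1ccccc1
Why: O-silylation of an alcohol with a chlorosilane under amine/DMAP catalysis; the Si–H chlorosilane is small enough to reach the tertiary hydroxyl, and the product is passed quickly through deactivated silica and used at once.

**Step 3**
Reactants: 6 [(3-nonadecylpenta-1,4-dien-3-yl)oxy]diphenylsilane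
Product: 7 (5R)-5-ethenyl-5-nonadecyl-2,2-diphenyl-1,2-oxasilolane
Conditions: [RhCl(C2H4)2]2 (1 mol %), DIOP (2.4 mol %, the enantiomer that gives 5R), ClCH2CH2Cl (0.1 M), 30 °C
Reagents that add atoms: none
Why: Proposed new method: oxidative addition of the Si–H bond to the monovalent rhodium–diphosphine complex gives a trivalent rhodium silyl hydride held next to both vinyl groups by the Si–O tether, one vinyl group inserts, and reductive elimination forms the Si–C bond at the terminal carbon and returns monovalent rhodium. The closest known reaction is the rhodium–diphosphine intramolecular hydrosilylation of allylic hydrosilyl ethers, including its use to desymmetrize secondary bis(2-propenyl)carbinol diarylsilyl ethers; the extension is to a tertiary carbinol with unsubstituted vinyl groups, where the choice of alkene is the only stereogenic event. The oxasilolane closes in the 5-endo-trig mode, the 4-exo alternative being a strained 1,2-oxasiletane. C5 becomes stereogenic by enantiotopic group selection under control of the chiral diphosphine on rhodium, which must read the difference between the nonadecyl chain and the spectator vinyl group in the two diastereomeric chelated silyl–alkene complexes. The step needs group selectivity and terminal regioselectivity: the one-atom O–Si tether secures the latter, the single Si–H bond limits the reaction to one alkene, and the fully substituted carbinol carbon has no allylic hydrogen, so isomerization to a silyl enol ether cannot compete.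

**Step 4**
Reactants: 7 (5R)-5-ethenyl-5-nonadecyl-2,2-diphenyl-1,2-oxasilolane
Product: 8 (3R)-3-ethenyldocosane-1,3-diol
Conditions: 30% aq H2O2, KF, KHCO3, THF/MeOH 1:1, rt → 40 °C
Reagents that add atoms: hydrogen peroxide, OO
Why: Tamao oxidation, in which fluoride-activated alkoxysilicon takes up peroxide and the alkyl carbon migrates from silicon to oxygen; the tertiary C–O bond is only released from silicon and never broken, so the configuration of the carbinol centre is kept, and the vinyl group is inert to these conditions.

**Step 5**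
Reactants: 8 (3R)-3-ethenyldocosane-1,3-diol
Product: 9 (3R)-3-ethenyl-3-hydroxydocosanal
Conditions: TEMPO (0.1 equiv), PhI(OAc)2 (1.1 equiv), CH2Cl2, rt; crude aldehyde used at once
Reagents that add atoms: none
Why: Oxoammonium (TEMPO) oxidation, which converts the primary alcohol into the aldehyde while the tertiary alcohol cannot be oxidized, and whose base-free medium spares the β-hydroxy aldehyde from retro-aldol cleavage and dehydration.

**Step 6**
Reactants: 9 (3R)-3-ethenyl-3-hydroxydocosanal; 10 allylmagnesium bromide
Product: 11 (4RS,6R)-6-ethenylpentacos-1-ene-4,6-diol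
Conditions: 10 (2.5 equiv), THF, −78 °C; then aq NH4Cl
Reagents that add atoms: allylmagnesium bromide, C=CC[Mg]Br
Why: Grignard addition to an aldehyde, in which one equivalent of 10 is spent on the tertiary hydroxyl and the next adds to the carbonyl faster than the magnesium aldolate can fragment at −78 °C; the new C4 carbinol centre forms as a mixture of epimers, which is acceptable because step 8 oxidizes it.

**Step 7**
Reactants: 11 (4RS,6R)-6-ethenylpentacos-1-ene-4,6-diol
Product: 12 (1RS,3R)-3-nonadecylcyclohex-4-ene-1,3-diol
Conditions: second-generation Grubbs catalyst RuCl2(=CHPh)(PCy3)(H2IMes) (3 mol %), CH2Cl2 (0.005 M), 40 °C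
Reagents that add atoms: none
Why: Ring-closing metathesis of the octa-1,7-diene unit to a cyclohexene with loss of ethene; free hydroxyl groups are tolerated by the ruthenium carbene and high dilution suppresses cross-metathesis.

**Step 8**
Reactants: 12 (1RS,3R)-3-nonadecylcyclohex-4-ene-1,3-diol
Product: 13 (5R)-5-hydroxy-5-nonadecylcyclohex-3-en-1-one
Conditions: Dess–Martin periodinane (1.3 equiv), NaHCO3, CH2Cl2, 0 °C → rt
Reagents that add atoms: none
Why: Dess–Martin oxidation of the secondary alcohol, which converges both C1 epimers on one ketone and neither oxidizes nor transposes the tertiary allylic alcohol.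

**Step 9**
Reactants: 13 (5R)-5-hydroxy-5-nonadecylcyclohex-3-en-1-one
Product: 14 (5S)-5-hydroxy-5-nonadecylcyclohex-2-en-1-one
Conditions: Et3N (1.5 equiv), CH2Cl2, 0 °C → rt
Reagents that add atoms: none
Why: Base-mediated isomerization of a β,γ-enone to the conjugated enone through the dienolate (removal of the doubly activated C2 proton, reprotonation at C4); hydroxide is a poor leaving group under amine catalysis, C5 is not touched, and its descriptor becomes S only through the changed CIP ranking of C4 and C6.

**Compound list**

1 | methyl icosanoate | CCCCCCCCCCCCCCCCCCCC(=O)OC | starting material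
2 | vinylmagnesium bromide | C=C[Mg]Br | starting material
3 | docos-1-en-3-one | CCCCCCCCCCCCCCCCCCCC(=O)C=C | intermediate
4 | 3-nonadecylpenta-1,4-dien-3-ol | CCCCCCCCCCCCCCCCCCCC(O)(C=C)C=C | intermediate
5 | chlorodiphenylsilane | Cl[SiH](c1ccccc1)c1ccccc1 | starting material
6 | [(3-nonadecylpenta-1,4-dien-3-yl)oxy]diphenylsilane | CCCCCCCCCCCCCCCCCCCC(O[SiH](c1ccccc1)c1ccccc1)(C=C)C=C | intermediate
7 | (5R)-5-ethenyl-5-nonadecyl-2,2-diphenyl-1,2-oxasilolane | CCCCCCCCCCCCCCCCCCC[C@]1(C=C)CC[Si](c2ccccc2)(c2ccccc2)O1 | intermediate
8 | (3R)-3-ethenyldocosane-1,3-diol | CCCCCCCCCCCCCCCCCCC[C@](O)(C=C)CCO | intermediate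
9 | (3R)-3-ethenyl-3-hydroxydocosanal | CCCCCCCCCCCCCCCCCCC[C@](O)(C=C)CC=O | intermediate
10 | allylmagnesium bromide | C=CC[Mg]Br | starting material
11 | (4RS,6R)-6-ethenylpentacos-1-ene-4,6-diol | CCCCCCCCCCCCCCCCCCC[C@](O)(C=C)CC(O)CC=C | intermediate
12 | (1RS,3R)-3-nonadecylcyclohex-4-ene-1,3-diol | CCCCCCCCCCCCCCCCCCC[C@]1(O)C=CCC(O)C1 | intermediate
13 | (5R)-5-hydroxy-5-nonadecylcyclohex-3-en-1-one | CCCCCCCCCCCCCCCCCCC[C@]1(O)C=CCC(=O)C1 | intermediate
14 | (5S)-5-hydroxy-5-nonadecylcyclohex-2-en-1-one | CCCCCCCCCCCCCCCCCCC[C@]1(O)CC=CC(=O)C1 | target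

**Step count and risks**

Total step count: 9. Longest linear sequence: 9 steps (1 → 14).

Steps most likely to fail:

1. Step 3 (proposed new method). The catalyst may discriminate poorly between the two enantiotopic vinyl groups, or turn over slowly at the crowded tertiary silyl ether. The fallback uses known chemistry and replaces catalyst control by classical resolution; it sets out from 6 and comes back at 8. Hydrosilylation of 6 with the achiral catalyst RhCl(PPh3)3 should give rac-5-ethenyl-5-nonadecyl-2,2-diphenyl-1,2-oxasilolane F1. Tamao oxidation (H2O2, KF, KHCO3) should give rac-3-ethenyldocosane-1,3-diol F2. Acylation of the primary hydroxyl with (1S)-camphanic chloride (pyridine, DMAP) should give two diastereomeric esters. (3R)-3-ethenyl-3-hydroxydocosyl (1S,4R)-4,7,7-trimethyl-3-oxo-2-oxabicyclo[2.2.1]heptane-1-carboxylate F3 would be separated by crystallization or preparative HPLC from (3S)-3-ethenyl-3-hydroxydocosyl (1S,4R)-4,7,7-trimethyl-3-oxo-2-oxabicyclo[2.2.1]heptane-1-carboxylate F4. Saponification of F3 (KOH, MeOH/THF) returns diol 8.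

2. Step 5. The β-hydroxy aldehyde may lose water to the conjugated dienal or undergo retro-aldol cleavage during oxidation, handling or the following Grignard addition. The fallback keeps the tertiary oxygen masked while the aldehyde exists; it sets out from 8 and comes back at 11. Et3SiOTf and 2,6-lutidine should convert 8 into (3R)-3-ethenyl-1,3-bis[(triethylsilyl)oxy]docosane F5. Swern conditions ((COCl)2, DMSO, Et3N, −78 → −20 °C) oxidize the primary triethylsilyl ether directly and should give (3R)-3-ethenyl-3-[(triethylsilyl)oxy]docosanal F6. Allylmagnesium bromide 10 at −78 °C should give (4RS,6R)-6-ethenyl-6-[(triethylsilyl)oxy]pentacos-1-en-4-ol F7. Bu4NF in THF removes the silyl group and returns diol 11.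

3. Step 9. The dienolate may expel the C5 hydroxyl (vinylogous E1cB elimination) with aromatization of the ring, or the isomerization may stall. The fallback installs the C2=C3 alkene by dehydrogenation of a saturated ketone instead of by alkene migration; it sets out from 12 and comes back at 14. Hydrogenation (H2, PtO2, EtOAc) should give (1S,3RS)-1-nonadecylcyclohexane-1,3-diol F8. Dess–Martin oxidation should give (3S)-3-hydroxy-3-nonadecylcyclohexan-1-one F9. LiN(iPr)2 and Me3SiCl in THF at −78 °C should silylate the tertiary hydroxyl and trap the kinetic enolate on the side remote from the quaternary carbon, giving {[(5S)-5-nonadecylcyclohex-1-ene-1,5-diyl]bis(oxy)}bis(trimethylsilane) F10. Saegusa–Ito dehydrogenation with Pd(OAc)2 in MeCN should give (5S)-5-nonadecyl-5-[(trimethylsilyl)oxy]cyclohex-2-en-1-one F11. HF·pyridine in THF at 0 °C removes the silyl group and gives 14.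

**Further compounds**

F1 | step 3 | rac-5-ethenyl-5-nonadecyl-2,2-diphenyl-1,2-oxasilolane | CCCCCCCCCCCCCCCCCCCC1(C=C)CC[Si](c2ccccc2)(c2ccccc2)O1
F2 | step 3 | rac-3-ethenyldocosane-1,3-diol | CCCCCCCCCCCCCCCCCCCC(O)(C=C)CCO
F3 | step 3 | (3R)-3-ethenyl-3-hydroxydocosyl (1S,4R)-4,7,7-trimethyl-3-oxo-2-oxabicyclo[2.2.1]heptane-1-carboxylate | CCCCCCCCCCCCCCCCCCC[C@](O)(C=C)CCOC(=O)[C@]12OC(=O)[C@](C)(CC1)C2(C)C
F4 | step 3 | (3S)-3-ethenyl-3-hydroxydocosyl (1S,4R)-4,7,7-trimethyl-3-oxo-2-oxabicyclo[2.2.1]heptane-1-carboxylate | CCCCCCCCCCCCCCCCCCC[C@@](O)(C=C)CCOC(=O)[C@]12OC(=O)[C@](C)(CC1)C2(C)C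
F5 | step 5 | (3R)-3-ethenyl-1,3-bis[(triethylsilyl)oxy]docosane | CCCCCCCCCCCCCCCCCCC[C@](O[Si](CC)(CC)CC)(C=C)CCO[Si](CC)(CC)CC
F6 | step 5 | (3R)-3-ethenyl-3-[(triethylsilyl)oxy]docosanal | CCCCCCCCCCCCCCCCCCC[C@](O[Si](CC)(CC)CC)(C=C)CC=O
F7 | step 5 | (4RS,6R)-6-ethenyl-6-[(triethylsilyl)oxy]pentacos-1-en-4-ol | CCCCCCCCCCCCCCCCCCC[C@](O[Si](CC)(CC)CC)(C=C)CC(O)CC=C
F8 | step 9 | (1S,3RS)-1-nonadecylcyclohexane-1,3-diol | CCCCCCCCCCCCCCCCCCC[C@]1(O)CCCC(O)C1
F9 | step 9 | (3S)-3-hydroxy-3-nonadecylcyclohexan-1-one | CCCCCCCCCCCCCCCCCCC[C@]1(O)CCCC(=O)C1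
F10 | step 9 | {[(5S)-5-nonadecylcyclohex-1-ene-1,5-diyl]bis(oxy)}bis(trimethylsilane) | CCCCCCCCCCCCCCCCCCC[C@]1(O[Si](C)(C)C)CCC=C(O[Si](C)(C)C)C1
F11 | step 9 | (5S)-5-nonadecyl-5-[(trimethylsilyl)oxy]cyclohex-2-en-1-one | CCCCCCCCCCCCCCCCCCC[C@]1(O[Si](C)(C)C)CC=CC(=O)C1
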